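The synthesis rests on closing the oxepane last, at the C15–C16 bond. The precursor is the tricyclic core with a methoxymethyl ether on the tertiary C3 oxygen and an ethynyl group on cyclohexane carbon C14. Me2BBr turns the acetal into a bromomethyl ether and the C3–O–CH2 radical adds 7-exo-dig to the alkyne, so the protecting group becomes C16 and the 3-methyleneoxepane forms in one operation. The step exploits the rigid C3–C2–C1–C14 chain (C1–C2 in the tetrahydrofuran, C1–C14 in the cyclohexane), which holds the C3 oxygen beside C15. Hydrogenation then sets C15. One stereocentre from a CBS reduction relays all the others.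

Key step: step 22

Remark: atoms carry asbestinin numbers (oxonane C2–C9 with O bridging C2/C9; cyclohexane C1, C10–C14; C15 CH, C16 OCH2, C17–C20 methyls on C15, C3, C7, C12); "as in 35" means the same spatial arrangement as in the target; 1, 2 and 23 are taken as commercial, and the exposed face of the C6=C7 alkene is assumed to be the one remote from the C3 oxygen.

Step 1
Reactants: 1 [2-(1,3-dioxolan-2-yl)ethyl]magnesium bromide (THF solution); 2 N-methoxy-N-methylmethacrylamide
Product: 3 1-(1,3-dioxolan-2-yl)-4-methylpent-4-en-3-one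
Conditions: THF, −20 → 0 °C; sat. aq. NH4Cl
Reagents that add atoms: none
Why: Weinreb ketone synthesis; the chelated tetrahedral adduct persists until work-up, so the Grignard reagent adds once and the enone is released only on quench.

Step 2
Reactants: 3 1-(1,3-dioxolan-2-yl)-4-methylpent-4-en-3-one
Product: 4 (S)-1-(1,3-dioxolan-2-yl)-4-methylpent-4-en-3-ol
Conditions: (R)-2-methyl-CBS-oxazaborolidine (10 mol%), catecholborane, toluene, −78 °C; aqueous work-up
Reagents that add atoms: none
Why: Corey–Bakshi–Shibata reduction; the isopropenyl group acts as the large substituent, so the (R)-catalyst should give the (S)-carbinol, the only stereocentre set by catalysis.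

Step 3
Reactants: 4 (S)-allylic alcohol; 5 ethyl propiolate
Product: 6 ethyl (E)-3-{[(3S)-1-(1,3-dioxolan-2-yl)-4-methylpent-4-en-3-yl]oxy}prop-2-enoate
Conditions: N-methylmorpholine (cat.), CH2Cl2, rt
Reagents that add atoms: none
Why: amine-catalysed oxa-Michael addition of the alcohol to the ynoate gives the (E)-β-alkoxyacrylate without touching the stereocentre.

Step 4
Reactants: 6 β-alkoxyacrylate acetal
Product: 7 ethyl (E)-3-{[(3S)-2-methyl-6-oxohex-1-en-3-yl]oxy}prop-2-enoate
Conditions: 2 M HCl, THF, rt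
Reagents that add atoms: water, O
Why: acid hydrolysis of the dioxolane; the vinylogous carbonate and the allylic ether tolerate dilute acid.

Step 5
Reactants: 7 aldehyde
Product: 8 ethyl 2-[(2S,3R,6S)-3-hydroxy-6-(prop-1-en-2-yl)oxan-2-yl]acetate
Conditions: SmI2 (2.5 equiv), MeOH, THF, 0 °C
Reagents that add atoms: none
Why: SmI2 ketyl–acrylate reductive cyclisation (6-exo); a chair transition state with isopropenyl and acrylate equatorial gives the 2,6-cis ring, and the samarium-bound ketyl oxygen sits equatorial, trans to the new side chain.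

Step 6
Reactants: 8 tetrahydropyranol ester
Product: 9 ethyl 2-[(2S,6S)-3-oxo-6-(prop-1-en-2-yl)oxan-2-yl]acetate
Conditions: Dess–Martin periodinane, CH2Cl2, rt
Reagents that add atoms: none
Why: Dess–Martin oxidation; the C3 carbinol centre is erased on purpose so that it can be rebuilt with the methyl group and the opposite oxygen orientation.

Step 7
Reactants: 9 tetrahydropyran-3-one ester
Product: 11 ethyl 2-[(2S,3S,6S)-3-[(tert-butyldimethylsilyl)oxy]-3-methyl-6-(prop-1-en-2-yl)oxan-2-yl]acetate, via magnesium alkoxide 10 (not isolated)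
Conditions: MeMgCl, toluene/THF, −78 °C; then TBSOTf, −78 → 0 °C
Reagents that add atoms: methylmagnesium chloride, C[Mg]Cl; tert-butyldimethylsilyl trifluoromethanesulfonate, CC(C)(C)[Si](C)(C)OS(=O)(=O)C(F)(F)F
Why: Grignard addition, chemoselective for the ketone at −78 °C; methyl attacks equatorially, anti to the C2 side chain (reinforced by magnesium chelation between carbonyl and ring oxygen), leaving the C3 oxygen axial and cis to the side chain, and silylation in the flask forestalls lactonisation.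

Step 8
Reactants: 11 silyl ether ester
Product: 12 2-[(2S,3S,6S)-3-[(tert-butyldimethylsilyl)oxy]-3-methyl-6-(prop-1-en-2-yl)oxan-2-yl]acetic acid
Conditions: LiOH, THF/H2O, rt; 1 M HCl to pH 4
Reagents that add atoms: lithium hydroxide, [Li+].[OH-]
Why: ester saponification; the hindered tertiary silyl ether is stable to aqueous hydroxide.

Step 9
Reactants: 12 acid
Product: 14 1-diazo-3-[(2S,3S,6S)-3-[(tert-butyldimethylsilyl)oxy]-3-methyl-6-(prop-1-en-2-yl)oxan-2-yl]propan-2-one, via mixed anhydride 13 (not isolated)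
Conditions: i-BuOCOCl, Et3N, Et2O, −20 °C; CH2N2, Et2O, 0 °C → rt
Reagents that add atoms: diazomethane, C=[N+]=[N-]
Why: acylation of diazomethane by the mixed carbonic anhydride (the first stage of an Arndt–Eistert sequence) gives the α-diazoketone under non-acidic conditions.

Step 10
Reactants: 14 diazoketone
Product: 15 (1S,2S,5Z,8S)-2-[(tert-butyldimethylsilyl)oxy]-2,6-dimethyl-11-oxabicyclo[6.2.1]undec-5-en-9-one
Conditions: Cu(hfacac)2 (copper bis(hexafluoroacetylacetonate), 5 mol%), CH2Cl2, reflux; then EtSH, AIBN (cat.), PhH, 80 °C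
Reagents that add atoms: none
Why: the copper carbenoid forms a five-membered oxonium ylide with the ring oxygen, and [2,3]-sigmatropic rearrangement of the allylic C6–O bond expands the ring to the oxygen-bridged nine-membered ring; the bridge fixes C9 cis to C2, and thiyl-radical isomerisation converts any (E)-alkene to the (Z)-isomer.

Step 11
Reactants: 15 bicyclic ketone silyl ether
Product: 16 (1S,2S,5Z,8S)-2-hydroxy-2,6-dimethyl-11-oxabicyclo[6.2.1]undec-5-en-9-one
Conditions: Bu4NF, THF, 50 °C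
Reagents that add atoms: none
Why: fluoride cleavage of the tertiary silyl ether frees the C3 hydroxyl, which cannot form a hemiketal with C10 because that would need a norbornane-type bridge.

Step 12
Reactants: 16 bicyclic hydroxy ketone
Product: 19 (1S,2S,5R,6R,8S)-2,5-dihydroxy-2,6-dimethyl-11-oxabicyclo[6.2.1]undecan-9-one, via dimethylsilyl ether 17 (not isolated), via cyclic siloxane 18 (not isolated)
Conditions: ClSiHMe2, Et3N, DMAP (cat.), CH2Cl2, 0 °C; Pt2(dvtms)3 (dvtms = 1,3-divinyltetramethyldisiloxane, 1 mol%), toluene, 60 °C; then KF, KHCO3, 30% H2O2, THF/MeOH, rt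
Reagents that add atoms: hydrogen peroxide, OO
Why: platinum-catalysed intramolecular hydrosilylation from the C3–O–SiHMe2 tether (6-exo, syn) puts Si on C6 and H on C7 on the ring face that carries the C3 oxygen, and Tamao–Fleming oxidation replaces Si by OH with retention, so C6 and C7 are both relayed from C3 in one event.

Step 13
Reactants: 19 diol
Product: 20 (1S,2S,5R,6R,8S)-2-hydroxy-5-methoxy-2,6-dimethyl-11-oxabicyclo[6.2.1]undecan-9-one
Conditions: Me3OBF4, 1,8-bis(dimethylamino)naphthalene, CH2Cl2, 0 °C → rt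
Reagents that add atoms: trimethyloxonium tetrafluoroborate, C[O+](C)C.F[B-](F)(F)F
Why: O-methylation with Meerwein's salt under non-enolising conditions selects the secondary C6 hydroxyl over the hindered tertiary C3 hydroxyl.

Step 14
Reactants: 20 methyl ether
Product: 21 (1S,2S,5R,6R,8S)-5-methoxy-2-(methoxymethoxy)-2,6-dimethyl-11-oxabicyclo[6.2.1]undecan-9-one
Conditions: MOMCl, i-Pr2NEt, NaI (cat.), ClCH2CH2Cl, 50 °C
Reagents that add atoms: chloromethyl methyl ether, COCCl
Why: alkylation of the tertiary alcohol by the oxocarbenium-type electrophile under mild base installs the acetal that protects C3–O and later supplies C16.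

Step 15
Reactants: 21 methoxymethyl ether ketone
Product: 22 (1S,2S,5R,6R,8S)-5-methoxy-2-(methoxymethoxy)-2,6-dimethyl-11-oxabicyclo[6.2.1]undec-9-en-9-yl trifluoromethanesulfonate
Conditions: KN(SiMe3)2, THF, −78 °C; PhNTf2, −78 → 0 °C
Reagents that add atoms: N-phenylbis(trifluoromethanesulfonimide), O=S(=O)(N(c1ccccc1)S(=O)(=O)C(F)(F)F)C(F)(F)F
Why: kinetic deprotonation at the C1 methylene (C9 is a bridgehead α-alkoxy methine) and O-triflation of the enolate give the C1=C10 enol triflate.

Step 16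
Reactants: 23 1-ethoxyprop-1-yne
Product: 24 tributyl[(1E)-1-ethoxyprop-1-en-1-yl]stannane
Conditions: Bu3SnH, Pd(PPh3)4 (2 mol%), THF, 0 °C
Reagents that add atoms: tributyltin hydride, CCCC[SnH](CCCC)CCCC
Why: palladium-catalysed syn-hydrostannation of the ynol ether, with tin going to the oxygen-bearing carbon, gives the stannane in which OEt and CH3 are cis.

Step 17
Reactants: 22 enol triflate; 24 stannane
Product: 25 (1S,2S,5R,6R,8S)-9-[(1Z)-1-ethoxyprop-1-en-1-yl]-5-methoxy-2-(methoxymethoxy)-2,6-dimethyl-11-oxabicyclo[6.2.1]undec-9-ene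
Conditions: Pd(PPh3)4 (5 mol%), LiCl, THF, 65 °C
Reagents that add atoms: none
Why: Stille coupling with retention of alkene geometry gives the 2-ethoxy diene whose C12 methyl is "outside".

Step 18
Reactants: 25 ethoxy diene; 26 acrolein
Product: 27 tricyclic endo aldehyde (C10=C11 ethyl enol ether; C1 and C12 as in 35; C14–CHO cis to the C1–C2 bond, i.e. 14-epi)
Conditions: acrolein (5 equiv), BHT (cat.), toluene, 40 °C
Reagents that add atoms: none
Why: Diels–Alder reaction; the dienophile adds to the diene face anti to the C3–C8 bridge (sets C1), the suprafacial addition carries the (Z)-enol ether geometry into C12 (methyl cis to C2), the 2-ethoxy group directs the formyl carbon to C14, and the endo mode gives the C14 epimer that step 19 corrects.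

Step 19
Reactants: 27 endo aldehyde
Product: 30 tricyclic alkynyl ketone (C11 ketone; C14 ethynyl; C1, C10, C12, C14 as in 35), via trans aldehyde 28 (not isolated), via alkyne enol ether 29 (not isolated)
Conditions: K2CO3, MeOH, rt; dimethyl (1-diazo-2-oxopropyl)phosphonate, rt; aqueous work-up; 0.1 M HCl, THF, 0 °C
Reagents that add atoms: dimethyl (1-diazo-2-oxopropyl)phosphonate, COP(=O)(OC)C(=[N+]=[N-])C(C)=O; water, O
Why: carbonate epimerises the aldehyde to the equatorial isomer trans to C2 (relieving its 1,3-diaxial clash with the C12 methyl) while the enol ether keeps C12 non-enolisable, Ohira–Bestmann homologation gives the alkyne, and dilute acid hydrolyses the enol ether with protonation of C10 on the convex face (cis ring fusion).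

Step 20
Reactants: 30 alkynyl ketone
Product: 31 tricyclic alkynyl alcohol (C11–OH cis to the C12 methyl and to C9, as in 35)
Conditions: NaBH4, CeCl3·7H2O, MeOH, −40 °C
Reagents that add atoms: none
Why: Luche-type reduction; hydride attacks C11 from the convex face opposite the tetrahydrofuran and the C12 methyl, and the near-neutral cold conditions leave the epimerisable C12 centre untouched.

Step 21
Reactants: 31 alkynyl alcohol
Product: 32 tricyclic alkynyl acetate (C3–OCH2OCH3, C6–OCH3, C11–OAc, C14–C≡CH; all stereocentres as in 35)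
Conditions: Ac2O, pyridine, DMAP (cat.), CH2Cl2, rt
Reagents that add atoms: acetic anhydride, CC(=O)OC(C)=O
Why: DMAP-catalysed acetylation of the secondary alcohol with retention at C11.

Step 22
Reactants: 32 alkynyl acetate
Product: 34 15(17)-methylene oxepane (tetracycle with exocyclic C15=C17; other stereocentres as in 35), via bromomethyl ether 33 (not isolated)
Conditions: Me2BBr, CH2Cl2, −78 °C; volatiles removed cold in vacuo; (Me3Si)3SiH, AIBN (cat.), PhH (0.005 M), 80 °C, slow addition
Reagents that add atoms: none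
Why: Me2BBr cleaves the methoxymethyl acetal at −78 °C to the bromomethyl ether 33, the silyl radical abstracts bromine to give the nucleophilic C3–O–CH2 radical, this adds to C15 of the ethynyl group, and the vinyl radical at C17 takes hydrogen from (Me3Si)3SiH to carry the chain. The closest known reaction type is the stannane- or silane-mediated cyclisation of alkoxymethyl radicals, generated from α-halo or α-seleno ethers, onto alkenes and alkynes. The oxepane (C3, O, C16, C15, C14, C1, C2) closes in the 7-exo-dig mode. No stereocentre is created: C15 becomes the sp2 carbon of an exocyclic methylene and is set in step 23, while C1, C2, C3 and C14 are untouched. The step needs exo over 8-endo attack, secured because endo closure would put the linear C14–C15≡C17 unit inside an eight-membered transition ring, and cyclisation over direct reduction, secured by the equatorial C2 and C14 substituents holding C16 beside C15, by the slow hydrogen donor and by high dilution. Chemoselectivity of Me2BBr for the acetal over acetate, methyl ether and alkyne rests on the low temperature.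

Step 23
Reactants: 34 methylene oxepane
Product: 35 CNP0289153.2, (1S,2S,3S,6R,7R,9S,10R,11R,12R,14S,15R)-11-acetoxy-6-methoxy asbestinin-type tetracycle
Conditions: H2 (1 atm), RhCl(PPh3)3 (10 mol%), PhH, rt
Reagents that add atoms: none
Why: homogeneous hydrogenation of the 1,1-disubstituted alkene without double-bond migration; hydrogen should reach C15 from the equatorial direction of the chair-like oxepane (the side of axial H14), because the axial path is hindered by axial H1 and the C13 methylene, leaving the new methyl axial and anti to H14 (15R).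

Compound list
1 | [2-(1,3-dioxolan-2-yl)ethyl]magnesium bromide | Br[Mg]CCC1OCCO1 | starting material
2 | N-methoxy-N-methylmethacrylamide | CON(C)C(=O)C(C)=C | starting material
3 | 1-(1,3-dioxolan-2-yl)-4-methylpent-4-en-3-one | CC(=C)C(=O)CCC1OCCO1 | intermediate
4 | (S)-1-(1,3-dioxolan-2-yl)-4-methylpent-4-en-3-ol | O[C@H](C(C)=C)CCC1OCCO1 | intermediate
5 | ethyl propiolate | CCOC(=O)C#C | starting material
6 | ethyl (E)-3-{[(3S)-1-(1,3-dioxolan-2-yl)-4-methylpent-4-en-3-yl]oxy}prop-2-enoate | CCOC(=O)/C=C/O[C@H](C(C)=C)CCC1OCCO1 | intermediate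
7 | ethyl (E)-3-{[(3S)-2-methyl-6-oxohex-1-en-3-yl]oxy}prop-2-enoate | CCOC(=O)/C=C/O[C@H](C(C)=C)CCC=O | intermediate
8 | ethyl 2-[(2S,3R,6S)-3-hydroxy-6-(prop-1-en-2-yl)oxan-2-yl]acetate | CCOC(=O)C[C@@H]1O[C@H](C(C)=C)CC[C@H]1O | intermediate
9 | ethyl 2-[(2S,6S)-3-oxo-6-(prop-1-en-2-yl)oxan-2-yl]acetate | CCOC(=O)C[C@@H]1O[C@H](C(C)=C)CCC1=O | intermediate
10 | chloromagnesium alkoxide of ethyl 2-[(2S,3S,6S)-3-hydroxy-3-methyl-6-(prop-1-en-2-yl)oxan-2-yl]acetate (not isolated) | CCOC(=O)C[C@@H]1O[C@H](C(C)=C)CC[C@]1(C)O[Mg]Cl | intermediate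
11 | ethyl 2-[(2S,3S,6S)-3-[(tert-butyldimethylsilyl)oxy]-3-methyl-6-(prop-1-en-2-yl)oxan-2-yl]acetate | CCOC(=O)C[C@@H]1O[C@H](C(C)=C)CC[C@]1(C)O[Si](C)(C)C(C)(C)C | intermediate
12 | 2-[(2S,3S,6S)-3-[(tert-butyldimethylsilyl)oxy]-3-methyl-6-(prop-1-en-2-yl)oxan-2-yl]acetic acid | OC(=O)C[C@@H]1O[C@H](C(C)=C)CC[C@]1(C)O[Si](C)(C)C(C)(C)C | intermediate
13 | isobutyl carbonic mixed anhydride of 12 (not isolated) | CC(C)COC(=O)OC(=O)C[C@@H]1O[C@H](C(C)=C)CC[C@]1(C)O[Si](C)(C)C(C)(C)C | intermediate
14 | 1-diazo-3-[(2S,3S,6S)-3-[(tert-butyldimethylsilyl)oxy]-3-methyl-6-(prop-1-en-2-yl)oxan-2-yl]propan-2-one | [N-]=[N+]=CC(=O)C[C@@H]1O[C@H](C(C)=C)CC[C@]1(C)O[Si](C)(C)C(C)(C)C | intermediate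
15 | (1S,2S,5Z,8S)-2-[(tert-butyldimethylsilyl)oxy]-2,6-dimethyl-11-oxabicyclo[6.2.1]undec-5-en-9-one | O=C1C[C@@H]2O[C@H]1C/C(C)=C\CC[C@]2(C)O[Si](C)(C)C(C)(C)C | intermediate
16 | (1S,2S,5Z,8S)-2-hydroxy-2,6-dimethyl-11-oxabicyclo[6.2.1]undec-5-en-9-one | O=C1C[C@@H]2O[C@H]1C/C(C)=C\CC[C@]2(C)O | intermediate
17 | dimethylsilyl ether of 16 at the C3 oxygen (not isolated) | O=C1C[C@@H]2O[C@H]1C/C(C)=C\CC[C@]2(C)O[SiH](C)C | intermediate
18 | cyclic siloxane, SiMe2 bridging the C3 oxygen and C6, H on C7 cis to Si (not isolated) | C[Si]3(C)[C@@H]1CC[C@](C)(O3)[C@H]2O[C@@H](C[C@H]1C)C(=O)C2 | intermediate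
19 | (1S,2S,5R,6R,8S)-2,5-dihydroxy-2,6-dimethyl-11-oxabicyclo[6.2.1]undecan-9-one | O[C@@H]1CC[C@](C)(O)[C@H]2O[C@@H](C[C@H]1C)C(=O)C2 | intermediate
20 | (1S,2S,5R,6R,8S)-2-hydroxy-5-methoxy-2,6-dimethyl-11-oxabicyclo[6.2.1]undecan-9-one | CO[C@@H]1CC[C@](C)(O)[C@H]2O[C@@H](C[C@H]1C)C(=O)C2 | intermediate
21 | (1S,2S,5R,6R,8S)-5-methoxy-2-(methoxymethoxy)-2,6-dimethyl-11-oxabicyclo[6.2.1]undecan-9-one | CO[C@@H]1CC[C@](C)(OCOC)[C@H]2O[C@@H](C[C@H]1C)C(=O)C2 | intermediate
22 | (1S,2S,5R,6R,8S)-5-methoxy-2-(methoxymethoxy)-2,6-dimethyl-11-oxabicyclo[6.2.1]undec-9-en-9-yl trifluoromethanesulfonate | CO[C@@H]1CC[C@](C)(OCOC)[C@H]2O[C@@H](C[C@H]1C)C(OS(=O)(=O)C(F)(F)F)=C2 | intermediate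
23 | 1-ethoxyprop-1-yne | CC#COCC | starting material
24 | tributyl[(1E)-1-ethoxyprop-1-en-1-yl]stannane | CCCC[Sn](CCCC)(CCCC)/C(OCC)=C/C | intermediate
25 | (1S,2S,5R,6R,8S)-9-[(1Z)-1-ethoxyprop-1-en-1-yl]-5-methoxy-2-(methoxymethoxy)-2,6-dimethyl-11-oxabicyclo[6.2.1]undec-9-ene | CO[C@@H]1CC[C@](C)(OCOC)[C@H]2O[C@@H](C[C@H]1C)C(/C(OCC)=C/C)=C2 | intermediate
26 | acrolein | C=CC=O | starting material
27 | tricyclic endo aldehyde: C10=C11 ethyl enol ether, C14–CHO cis to C1–C2 (14-epi), other centres as in 35 | CO[C@@H]1CC[C@](C)(OCOC)[C@H]2O[C@@H](C[C@H]1C)C3=C(OCC)[C@H](C)C[C@H](C=O)[C@H]23 | intermediate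
28 | tricyclic trans aldehyde: C14–CHO trans to C1–C2, as in 35 (not isolated) | CO[C@@H]1CC[C@](C)(OCOC)[C@H]2O[C@@H](C[C@H]1C)C3=C(OCC)[C@H](C)C[C@@H](C=O)[C@H]23 | intermediate
29 | tricyclic alkyne enol ether: C14 ethynyl, C10=C11 ethyl enol ether (not isolated) | CO[C@@H]1CC[C@](C)(OCOC)[C@H]2O[C@@H](C[C@H]1C)C3=C(OCC)[C@H](C)C[C@@H](C#C)[C@H]23 | intermediate
30 | tricyclic alkynyl ketone: C11 ketone, H10 cis to H1, centres as in 35 | CO[C@@H]1CC[C@](C)(OCOC)[C@H]2O[C@@H](C[C@H]1C)[C@@H]3C(=O)[C@H](C)C[C@@H](C#C)[C@H]23 | intermediate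
31 | tricyclic alkynyl alcohol: C11–OH cis to the C12 methyl, centres as in 35 | CO[C@@H]1CC[C@](C)(OCOC)[C@H]2O[C@@H](C[C@H]1C)[C@@H]3[C@H](O)[C@H](C)C[C@@H](C#C)[C@H]23 | intermediate
32 | tricyclic alkynyl acetate: C3–OCH2OCH3, C6–OCH3, C11–OAc, C14–C≡CH, centres as in 35 | CO[C@@H]1CC[C@](C)(OCOC)[C@H]2O[C@@H](C[C@H]1C)[C@@H]3[C@H](OC(C)=O)[C@H](C)C[C@@H](C#C)[C@H]23 | intermediate
33 | bromomethyl ether of the C3 oxygen, otherwise as 32 (not isolated) | CO[C@@H]1CC[C@](C)(OCBr)[C@H]2O[C@@H](C[C@H]1C)[C@@H]3[C@H](OC(C)=O)[C@H](C)C[C@@H](C#C)[C@H]23 | intermediate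
34 | 15(17)-methylene oxepane: tetracycle with exocyclic C15=C17, other centres as in 35 | CO[C@@H]1CC[C@]2(C)OCC(=C)[C@@H]3C[C@@H](C)[C@@H](OC(C)=O)[C@@H]4[C@H]3[C@@H]2O[C@H]4C[C@H]1C | intermediate
35 | CNP0289153.2, (1S,2S,3S,6R,7R,9S,10R,11R,12R,14S,15R) | CO[C@@H]1CC[C@]2(C)OC[C@H](C)[C@@H]3C[C@@H](C)[C@@H](OC(C)=O)[C@@H]4[C@H]3[C@@H]2O[C@H]4C[C@H]1C | target

Total step count: 23. Longest linear sequence: 22 steps (steps 1–15 and 17–23; step 16 makes the stannane).

Steps most likely to fail

Step 22. The alkoxymethyl radical may be reduced by the silane before it closes the ring, or the bromomethyl ether may hydrolyse during the solvent change. The fallback closes the same bond by a polar olefination and sets out from 32. Hydration of the alkyne (Ph3PAuNTf2 cat., MeOH/H2O) should give the C14 methyl ketone F1. Me2BBr at −78 °C followed by PPh3 converts the acetal into the (alkoxymethyl)triphenylphosphonium bromide F2. KN(SiMe3)2 in THF at −78 → 0 °C then brings about an intramolecular Wittig reaction to the cyclic enol ether F3 (C15=C16 inside the oxepane). Hydrogenation (H2, Pd/C, EtOAc) returns to the route at 35.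

Step 12. Platinum-catalysed delivery to the trisubstituted ring alkene may be slow, leaving room for intermolecular hydrosilylation or alkene migration. The fallback sets out from 15 and reaches C6/C7 by a stereospecific hydride shift. KN(SiMe3)2/PhNTf2 gives the silyl-protected enol triflate F4 (masking C10). mCPBA epoxidises C6=C7 on the exposed face to the epoxide F5. BF3·OEt2 at −78 °C opens it at C7, and the anti-periplanar 1,2-hydride shift from C6 (Meinwald rearrangement) gives the C6 ketone F6 with H7 on the inner face. LiBH(s-Bu)3 reduces from the exposed face to the C6 alcohol F7. Me3OBF4 with 1,8-bis(dimethylamino)naphthalene gives the methyl ether F8, Bu4NF the tertiary alcohol F9, and MOMCl/i-Pr2NEt returns to the route at 22.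

Step 23. Hydrogen may be delivered with poor facial selectivity at C15, or the alkene may migrate into the ring. The fallback sets out from 34 and uses reagent control. Hydroboration with (+)-Ipc2BH and oxidation with NaBO3·4H2O gives the C17 primary alcohol F10 (the other borane enantiomer if mismatched). TsCl/pyridine gives the tosylate F11. LiEt3BH reduces it to the methyl group and also removes the acetate, giving the 11-deacetyl compound F12. Ac2O/pyridine/DMAP returns to the route at 35.

Further compounds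
F1 | step 22 | C14 acetyl analogue of 32 (methyl ketone) | CO[C@@H]1CC[C@](C)(OCOC)[C@H]2O[C@@H](C[C@H]1C)[C@@H]3[C@H](OC(C)=O)[C@H](C)C[C@@H](C(C)=O)[C@H]23
F2 | step 22 | (alkoxymethyl)triphenylphosphonium bromide derived from F1 | CO[C@@H]1CC[C@](C)(OC[P+](c4ccccc4)(c5ccccc5)c6ccccc6)[C@H]2O[C@@H](C[C@H]1C)[C@@H]3[C@H](OC(C)=O)[C@H](C)C[C@@H](C(C)=O)[C@H]23.[Br-]
F3 | step 22 | cyclic enol ether with C15=C16 in the oxepane | CO[C@@H]1CC[C@]2(C)OC=C(C)[C@@H]3C[C@@H](C)[C@@H](OC(C)=O)[C@@H]4[C@H]3[C@@H]2O[C@H]4C[C@H]1C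
F4 | step 12 | enol triflate of 15 (C3 silyl ether, C6=C7 alkene) | FC(F)(F)S(=O)(=O)OC1=C[C@@H]2O[C@H]1C/C(C)=C\CC[C@]2(C)O[Si](C)(C)C(C)(C)C
F5 | step 12 | C6,C7-epoxide of F4, oxygen on the exposed face | [C@H]15CC[C@](C)(O[Si](C)(C)C(C)(C)C)[C@H]2O[C@@H](C[C@@]1(C)O5)C(OS(=O)(=O)C(F)(F)F)=C2
F6 | step 12 | C6 ketone with C7 as in 35 | O=C1CC[C@](C)(O[Si](C)(C)C(C)(C)C)[C@H]2O[C@@H](C[C@H]1C)C(OS(=O)(=O)C(F)(F)F)=C2
F7 | step 12 | C6 alcohol with C6 and C7 as in 35 | O[C@@H]1CC[C@](C)(O[Si](C)(C)C(C)(C)C)[C@H]2O[C@@H](C[C@H]1C)C(OS(=O)(=O)C(F)(F)F)=C2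
F8 | step 12 | C6 methyl ether, C3 silyl ether, enol triflate | CO[C@@H]1CC[C@](C)(O[Si](C)(C)C(C)(C)C)[C@H]2O[C@@H](C[C@H]1C)C(OS(=O)(=O)C(F)(F)F)=C2
F9 | step 12 | C6 methyl ether, free C3 hydroxyl, enol triflate | CO[C@@H]1CC[C@](C)(O)[C@H]2O[C@@H](C[C@H]1C)C(OS(=O)(=O)C(F)(F)F)=C2
F10 | step 23 | C17 primary alcohol of the tetracycle | CO[C@@H]1CC[C@]2(C)OC[C@H](CO)[C@@H]3C[C@@H](C)[C@@H](OC(C)=O)[C@@H]4[C@H]3[C@@H]2O[C@H]4C[C@H]1C
F11 | step 23 | C17 p-toluenesulfonate | CO[C@@H]1CC[C@]2(C)OC[C@H](COS(=O)(=O)c5ccc(C)cc5)[C@@H]3C[C@@H](C)[C@@H](OC(C)=O)[C@@H]4[C@H]3[C@@H]2O[C@H]4C[C@H]1C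
F12 | step 23 | 11-deacetyl 35 | CO[C@@H]1CC[C@]2(C)OC[C@H](C)[C@@H]3C[C@@H](C)[C@@H](O)[C@@H]4[C@H]3[C@@H]2O[C@H]4C[C@H]1C
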